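Your vessel is closed and stirred, and the decision for the next run is how much scavenger to charge.

    substrate + second chain carrier → released group + first chain carrier (k1 = 34000 M⁻¹ s⁻¹)
    scavenger + released group → scavenged by-product (k2 = 0.035 M⁻¹ s⁻¹)
    2 first chain carrier → ended chains B (k3 = 4 × 10⁸ M⁻¹ s⁻¹)
    2 second chain carrier → ended chains A (k4 = 4.2 × 10⁶ M⁻¹ s⁻¹)
    reagent + first chain carrier → target + second chain carrier (k5 = 7900 M⁻¹ s⁻¹)
    initiator → 2 initiating radical (k6 = 3.8 × 10⁻⁵ s⁻¹)
    reagent + released group ⇌ idle adduct, settled at all times (K7 = 21 M⁻¹)
    substrate + initiating radical → capped initiator + first chain carrier (k8 = 7.3 × 10⁵ M⁻¹ s⁻¹)

in all of them: substrate 0.074 M; reagent 1.10 equiv; initiator 0.65 mol%; time 5.0 h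
- green: scavenger 2.40 equiv
- violet: scavenger 4.80 equiv
- ochre: scavenger 1.20 equiv

- part of the substrate that has reacted at the end, green
- part of the substrate that has reacted at the end, violet
- part of the substrate that has reacted at the end, ochre
- what raising the equivalents of scavenger from its lowest to its highest value here does to the part of the substrate that has reacted (changes below 5 percentage points count as none) (it falls / it rises / no change)

- a species is counted by the substrate in it: one ended chains B counts as two
- amounts and yields of released group count idle adduct too
- a step written with two of one species runs at k times the square of its concentration and takes two of it each time
- run time (green): 5.0 h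

Treat the chain as a system with a nearly constant state and freeze that state. Each carrier is remade as fast as it goes, so in green [second chain carrier]/[first chain carrier] starts near 0.256. With that ratio, the ending of first chain carriers runs about 1460 times faster than the ending of second chain carriers. Set the radicals from the initiator equal to the loss by that ending, and [first chain carrier] is the square root of the initiator's rate constant times [initiator] over the ending constant, 6.76 × 10⁻⁹ M at the start.

The reagent then decays pseudo-first-order at 5.34 × 10⁻⁵ s⁻¹, and this rate sags slowly as the initiator decays with a half-life of 5.1 h. Summing it over the run gives 0.814. This is the exposure, the time integral of the reagent's decay rate constant. It leaves 44.3% of the reagent. Adding the substrate capped by initiating radicals, I commit to 61.9% reacted.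

Scavenger reaches this through the idle adduct. In ochre, free released group has a half-life of 3.72 min by the scavenger step, with scavenger as charged, so early in the run its making by the chain balances its removal by scavenger, and [released group] stands near 0.00140 M. That holds back about 2.94% of the reagent as idle adduct. That costs about 1.2 percentage points of conversion, so I would charge the ochre amount.

The forecast gives 61.5% for green, 61.7% for violet and 60.9% for ochre, with no change, on this ground: “Even the lowest scavenger loading removes the released group within minutes”.

The simulation gives 61.5% for green, 61.7% for violet and 61.0% for ochre, so from lowest to highest scavenger the answer is no change, a change of 0.69 points. Green ends with 44.4% of its reagent. Now take the neighbour of green charged with 0.39 mol% of initiator, the other charges and the time held. Its exposure scales with the square root of that charge, to 0.631, which leaves 53.2% of the reagent and gives 51.8% reacted. That flask ends with 53% of its reagent and 51.5% of its substrate reacted.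

All constants were set for the occasion; the result is computed.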